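Readings and results stem from a simulated flask for substances that don't exist; scatter was added.

You cannot read the ratio of Z to J at 15 s off the noon run of this flask: its earliest reading stands at 0.667 min. It has to be reckoned, and I do it with one quantity.

- noon: E 0.90 M; Q 1.8 M; X 0.45 M; the very flask that is asked about, followed so far
- flask: E 0.90 M; Q 1.80 M; X 0.450 M; time 15 min

noon run (percent of the E charged)

| time / min | Z / % | J / % |
|---|---|---|
| 0.667 | 0.9 | 11.4 |
| 1.00 | 2.1 | 20.1 |
| 1.50 | 3.6 | 30.0 |
| 2.50 | 4.9 | 43.6 |
| 5.00 | 5.1 | 56.2 |
| 8.00 | 6.4 | 59.5 |

(readings scatter by 0.5 percentage points)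

- ratio of Z to J at 15 s
- ratio of Z to J at 2.0 min
- ratio of Z to J at 15 min

The proposed steps are these: E gives D, D meets Q to give J or meets X to give Z, E and J give G, and X gives L. Each rate is a constant times the amounts that meet, so the making of Z carries D and X while the making of J carries D and Q. Divide one by the other and D cancels, however little of it stands. What remains is a constant quotient times X over Q.

The readings give that quotient without any rate being known. The first one is poor, since 0.0789 rests on a Z of 0.9% with a scatter of 0.5 percentage points. So I sum the last three readings of Z and of J, which gives a ratio of 0.103. X was charged at a quarter of Q, so the read selectivity factor, the ratio of Z to J divided by X over Q at charge, is 0.412.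

This is a reading with two bends in it. The proposed step from X to L takes X from the making of Z, and the proposed step from E and J to G takes J away; J and Z together read just 65.9% at 8.00 min. I expect these to roughly offset each other, so I commit to 0.103 at all three times, trusting the earliest least.

The forecast, slightly above mine at 2.0 min, gives 0.1, 0.107 and 0.1, adding “so the ratio is frozen near 0.10”.

The flask gives 0.0895, 0.101 and 0.0982, against the 0.103 that 0.412 gives at its charges.

E → D (k = 0.00930 s⁻¹); Q + D → J (k = 0.0160 L mol⁻¹ s⁻¹); X + D → Z (k = 0.00560 L mol⁻¹ s⁻¹); E + J → G (k = 0.00990 L mol⁻¹ s⁻¹); X → L (k = 0.00240 s⁻¹) Half of the making of J up to 15 min is done by 1.64 min, earlier than the 3.80 min for half of the loss of X to L. At 1.50 min, X still holds 75.3% of its charge and Q holds 82.3%. Carried to the neighbouring flask with 0.18 M of X and its other charges unchanged, 0.412 gives 0.0412, and that flask stands at 0.0392 at 15 min.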